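The flask cannot keep its opening pace: at 0.0285 h⁻¹, the initial rate as a fraction of the substrate charge per hour, it would turn over 171% of that charge in 2.5 d.

- north-east: left-handed substrate 0.010 M; right-handed substrate 0.010 M; reagent 0.020 M; free catalyst 20 µM; racemization catalyst 24 µM; impurity 9.7 µM; the very flask that is asked about, followed so far
- flask: left-handed substrate 0.010 M; reagent 0.0200 M; free catalyst 20 µM; racemization catalyst 24 µM; impurity 9.7 µM; right-handed substrate 0.010 M; time 2.5 d

north-east run (percent of the left-handed substrate and right-handed substrate together charged)

| time / h | left-handed product / % | right-handed product / % |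
|---|---|---|
| 1.00 | 1.9 | 1.3 |
| 3.00 | 5.8 | 1.9 |
| 6.00 | 10.3 | 4.2 |
| 8.00 | 13.2 | 5.3 |
| 12.0 | 19.2 | 6.3 |

(readings scatter by 0.5 percentage points)

- free catalyst is single-handed; left-handed substrate and right-handed substrate are mirror images of each other, charged as a racemate, each of them at the stated concentration
- an excess is below zero if the other one leads

1. excess of left-handed product over right-handed product in the product at 80 min
2. excess of left-handed product over right-handed product in the product at 2.5 d
3. part of the left-handed substrate and right-handed substrate charged together that has reacted at 2.5 d

I reckoned that rate from the readings. The c of reagent starts at 0.020 M, equal to the two substrates together, so if one reagent goes with one substrate, both fall alike. The rate is then the initial rate times two equal slowing factors, each the part still left. Its mean over a run is the geometric mean of start and end, the initial rate times one such factor. At 12.0 h the products summed to 25.5%, a mean of 0.0212 h⁻¹, and dividing by the 74.5% left gives the initial rate above. The reading at 6.00 h gives 0.0283 h⁻¹.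

Carried to 2.5 d, the turned-over part over its rest equals 1.71, so I expected 63.1%. Each factor ends at 36.9%, and the final rate is 13.6% of the initial one. The reading to watch is at 1.25 d, where the rule asks for 46.1%. The rule is silent on the excess. The last reading shows 50.6%, which I took for 80 min, and I expected less by 2.5 d if the substrate tilted towards the right-handed form.

The forecast gave 47%, 42% and 62%: “The excess should erode a little if racemization lags”.

The flask gave 50.5%, 40.1% and 61.7%, which is 1.4 percentage points below my figure.

    reagent + racemization catalyst → spent catalyst A (k = 1.60 × 10⁻⁴ M⁻¹ s⁻¹)
    reagent + free catalyst + right-handed substrate → free catalyst + right-handed product (k = 10.0 M⁻² s⁻¹)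
    racemization catalyst + impurity → spent catalyst C (k = 42.0 M⁻¹ s⁻¹)
    left-handed substrate + racemization catalyst ⇌ right-handed substrate + racemization catalyst, rate k4*[racemization catalyst]*[left-handed substrate] forward; the back reaction follows from the equilibrium constant (k = 0.430 M⁻¹ s⁻¹)
    racemization catalyst → spent catalyst B (k = 2.10 × 10⁻⁶ s⁻¹)
    reagent + free catalyst + left-handed substrate → free catalyst + left-handed product (k = 31.0 M⁻² s⁻¹)

The neighbouring flask was charged with 0.0080 M of reagent, its other charges and its time held as in the recipe. I scaled the initial rate with c of reagent to 0.0114 h⁻¹, which over 2.5 d makes 68.4% of the substrate charge. Its two factors ended unequal, reagent at 25.0% and substrates at 70.0%, so their geometric mean is 41.8%. That reckons 28.6% turned over, and the neighbouring flask had reacted 30.0%, which is 1.4 points above it.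

All runs come from a simulation from invented constants; the scatter is artificial.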